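## Retrosynthetic overview

1. The hydroxyquinone is made last, by oxidising the resorcinol ring of the (3R)-isoflavan (7-O-methyllicoricidin) at C5′, as in the presumed biogenesis.
2. The pyran ring is closed at O1–C2 from an (R)-2-aryl-3-(2-hydroxyaryl)propanal acetal, giving a cyclic 2-methoxy acetal (the deoxo counterpart of the 2-hydroxyisoflavanone of isoflavone synthase), which is then reduced at C2.
3. The C3 stereocentre comes from an oxidative 2→3 shift of the B-ring aryl in an (E)-1,3-diarylpropene (a deoxo-chalcone, C6–C3–C6) with a chiral λ3-iodane.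
4. The diarylpropene comes from a Friedel–Crafts union of a symmetric 4-prenyl-3,5-dimethoxyphenol silyl ether (ring A) with a 1-arylallyl alcohol (ring B plus C3); both prenyl groups are put on the arenes first by directed lithiation.
5. Ring order: the A and B benzene rings are bought; the pyran ring forms in step 9 and the quinone ring in step 11.

Assumption: the known (R,R)-lactate aryl-λ3-iodane (two steps from 2-iodoresorcinol and methyl (S)-lactate, not counted) is taken to give the (R)-acetal; if induction is the reverse, its (S,S)-enantiomer is used with nothing else changed.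

## Route

**Step 1**
Reactants: 1 3,5-dimethoxyphenol
Product: 2 (3,5-dimethoxyphenoxy)tri(propan-2-yl)silane
Conditions: TIPSCl (1.1 eq), imidazole, DMF, rt
Reagents that add atoms: chlorotri(propan-2-yl)silane (TIPSCl), CC(C)[Si](Cl)(C(C)C)C(C)C
Why: Imidazole-promoted O-silylation gives a bulky, weakly coordinating OTIPS group that steers the next lithiation away from C2/C6 and shields the phenol from the iodane in step 7.

**Step 2**
Reactants: 2 (3,5-dimethoxyphenoxy)tri(propan-2-yl)silane; 3 1-bromo-3-methylbut-2-ene (prenyl bromide)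
Product: 5 [3,5-dimethoxy-4-(3-methylbut-2-en-1-yl)phenoxy]tri(propan-2-yl)silane, via 4-lithio silyl ether 4 (not isolated)
Conditions: n-BuLi (1.2 eq), THF, 0 °C→rt, 2 h; then 3, −78 °C→rt
Reagents that add atoms: none
Why: Directed ortho-metalation at the position flanked by both methoxy groups (the OTIPS group blocks its own ortho positions), followed by SN2 alkylation of the aryllithium by the allylic bromide.

**Step 3**
Reactants: 6 benzene-1,3-diol (resorcinol)
Product: 7 1,3-bis(methoxymethoxy)benzene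
Conditions: MOMCl (2.4 eq), i-Pr2NEt, CH2Cl2, 0 °C→rt
Reagents that add atoms: chloromethyl methyl ether (MOMCl), COCCl
Why: Base-mediated O-alkylation (MOM protection) installs two base-stable, strongly ortho-directing groups.

**Step 4**
Reactants: 7 1,3-bis(methoxymethoxy)benzene; 3 1-bromo-3-methylbut-2-ene
Product: 9 1,3-bis(methoxymethoxy)-2-(3-methylbut-2-en-1-yl)benzene, via 2-lithio bis-MOM ether 8 (not isolated)
Conditions: n-BuLi (1.1 eq), THF, 0 °C→rt, 1 h; then 3, −78 °C→rt
Reagents that add atoms: none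
Why: Directed ortho-metalation at C2 between the two OMOM groups (cooperative direction), then SN2 prenylation of the aryllithium.

**Step 5**
Reactants: 9 1,3-bis(methoxymethoxy)-2-(3-methylbut-2-en-1-yl)benzene; 10 prop-2-enal (acrolein)
Product: 12 rac-1-[2,4-bis(methoxymethoxy)-3-(3-methylbut-2-en-1-yl)phenyl]prop-2-en-1-ol, via 4-lithio prenyl arene 11 (not isolated)
Conditions: n-BuLi (1.1 eq), TMEDA, THF, −20→0 °C; then 10, −78 °C; H2O
Reagents that add atoms: none
Why: A second directed ortho-metalation next to an OMOM group (C4 and C6 are equivalent) and 1,2-addition of the hard aryllithium to the enal; the carbinol centre is racemic and is erased in step 6.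

**Step 6**
Reactants: 5 [3,5-dimethoxy-4-(3-methylbut-2-en-1-yl)phenoxy]tri(propan-2-yl)silane; 12 rac-1-[2,4-bis(methoxymethoxy)-3-(3-methylbut-2-en-1-yl)phenyl]prop-2-en-1-ol
Product: 13 {2-[(2E)-3-[2,4-bis(methoxymethoxy)-3-(3-methylbut-2-en-1-yl)phenyl]prop-2-en-1-yl]-3,5-dimethoxy-4-(3-methylbut-2-en-1-yl)phenoxy}tri(propan-2-yl)silane
Conditions: 5 (1.5 eq), Ca(NTf2)2 (5 mol%), n-Bu4NPF6 (5 mol%), CH2Cl2, 0 °C→rt, slow addition of 12
Reagents that add atoms: none
Why: Friedel–Crafts allylation through the 1-arylallyl cation (stabilised by the para-OMOM group), which the arene attacks with its only free, mutually equivalent positions at the unhindered cation terminus to give the conjugated (E)-alkene, the excess arene being far more nucleophilic than the prenyl alkenes.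

**Step 7**
Reactants: 13 the (E)-1,3-diarylpropene silyl ether
Product: 14 {2-[(2R)-2-[2,4-bis(methoxymethoxy)-3-(3-methylbut-2-en-1-yl)phenyl]-3,3-dimethoxypropyl]-3,5-dimethoxy-4-(3-methylbut-2-en-1-yl)phenoxy}tri(propan-2-yl)silane
Conditions: dimethyl (2R,2′R)-2,2′-{[2-(diacetoxy-λ3-iodanyl)-1,3-phenylene]bis(oxy)}dipropanoate (1.05 eq), BF3·OEt2 (2 eq), MeOH (10 eq), CH2Cl2, −78 °C; Et3N quench
Reagents that add atoms: methanol, CO
Why: Proposed new method: the BF3-activated chiral iodane adds face-selectively to the styrene (iodine to C3, methanol to benzylic C2), the electron-rich B-ring aryl then migrates from C2 to C3 anti to the departing aryl iodide with inversion (phenonium ion) and the C2 oxocarbenium ion is trapped by methanol, so the C3 configuration is set by the facial selectivity of iodination alone; chemoselectivity rests on the para-alkoxystyrene being the most π-nucleophilic site (against the isolated, doubly ortho-flanked prenyl alkenes) with 1.05 eq of oxidant at −78 °C; the closest known reactions are the enantioselective oxidative 1,2-aryl migration of aryl alkenes and chalcones to α-aryl acetals and ketones with lactate-based λ3-iodanes and the Tl(III)/I(III) 2,3-aryl shift of chalcones and flavanones to isoflavones.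

**Step 8**
Reactants: 14 the (R)-acetal silyl ether
Product: 15 2-[(2R)-2-[2,4-bis(methoxymethoxy)-3-(3-methylbut-2-en-1-yl)phenyl]-3,3-dimethoxypropyl]-3,5-dimethoxy-4-(3-methylbut-2-en-1-yl)phenol
Conditions: TBAF (1.1 eq), THF, 0 °C
Reagents that add atoms: none
Why: Fluoride-induced Si–O cleavage (desilylation) under basic conditions leaves the dimethyl acetal, the MOM ethers, the alkenes and C3 untouched.

**Step 9**
Reactants: 15 the (R)-phenol acetal
Product: 17 (3R)-3-[2,4-bis(methoxymethoxy)-3-(3-methylbut-2-en-1-yl)phenyl]-5,7-dimethoxy-6-(3-methylbut-2-en-1-yl)-3,4-dihydro-2H-chromene, via cyclic 2-methoxy acetal 16 (not isolated)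
Conditions: Et3SiH (5 eq), BF3·OEt2 (2 eq), CH2Cl2, −78 °C; cold NaHCO3 quench
Reagents that add atoms: none
Why: Lewis-acid transacetalisation lets the only free hydroxyl, the A-ring phenol, close the six-membered ring at C2, and the cyclic oxocarbenium ion is reduced by the silane (ionic hydrogenation, Kishi-type acetal reduction), hydride transfer at −78 °C being faster than loss of the C3 proton so that C3 stays (R).

**Step 10**
Reactants: 17 the (3R)-isoflavan bis-MOM ether
Product: 18 4-[(3R)-5,7-dimethoxy-6-(3-methylbut-2-en-1-yl)-3,4-dihydro-2H-chromen-3-yl]-2-(3-methylbut-2-en-1-yl)benzene-1,3-diol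
Conditions: 3 M aq. HCl, MeOH, 40 °C, short reaction time
Reagents that add atoms: none
Why: Acid-catalysed acetal exchange with methanol (MOM cleavage) under dilute acid at no more than 40 °C frees both phenols before the ortho-prenylphenol can cyclise to a dimethylchroman, and does not touch C3.

**Step 11**
Reactants: 18 the (3R)-isoflavan resorcinol
Product: 19 5-[(3R)-5,7-dimethoxy-6-(3-methylbut-2-en-1-yl)-3,4-dihydro-2H-chromen-3-yl]-2-hydroxy-3-(3-methylbut-2-en-1-yl)cyclohexa-2,5-diene-1,4-dione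
Conditions: Fremy's salt (2.5 eq), KH2PO4 buffer (pH 6), acetone/H2O, 0 °C→rt
Reagents that add atoms: Fremy's salt (dipotassium nitrosodisulfonate), [O]N(S(=O)(=O)[O-])S(=O)(=O)[O-].[K+].[K+]
Why: Teuber oxidation with Fremy's radical converts the 2′-phenol, whose para position C5′ is free, into the p-quinone while the 4′-OH remains as the quinone hydroxyl (attack through the 4′-OH gives the same compound as its tautomer), and alkenes, aryl methyl ethers and C3 are inert.

## Compound list

1 | 3,5-dimethoxyphenol | COc1cc(O)cc(OC)c1 | starting material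
2 | (3,5-dimethoxyphenoxy)tri(propan-2-yl)silane | COc1cc(O[Si](C(C)C)(C(C)C)C(C)C)cc(OC)c1 | intermediate
3 | 1-bromo-3-methylbut-2-ene (prenyl bromide) | CC(C)=CCBr | starting material
4 | [2,6-dimethoxy-4-(triisopropylsilyloxy)phenyl]lithium | [Li]c1c(OC)cc(O[Si](C(C)C)(C(C)C)C(C)C)cc1OC | intermediate
5 | [3,5-dimethoxy-4-(3-methylbut-2-en-1-yl)phenoxy]tri(propan-2-yl)silane | COc1cc(O[Si](C(C)C)(C(C)C)C(C)C)cc(OC)c1CC=C(C)C | intermediate
6 | benzene-1,3-diol (resorcinol) | Oc1cccc(O)c1 | starting material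
7 | 1,3-bis(methoxymethoxy)benzene | COCOc1cccc(OCOC)c1 | intermediate
8 | [2,6-bis(methoxymethoxy)phenyl]lithium | [Li]c1c(OCOC)cccc1OCOC | intermediate
9 | 1,3-bis(methoxymethoxy)-2-(3-methylbut-2-en-1-yl)benzene | COCOc1cccc(OCOC)c1CC=C(C)C | intermediate
10 | prop-2-enal (acrolein) | C=CC=O | starting material
11 | [2,4-bis(methoxymethoxy)-3-(3-methylbut-2-en-1-yl)phenyl]lithium | [Li]c1ccc(OCOC)c(CC=C(C)C)c1OCOC | intermediate
12 | rac-1-[2,4-bis(methoxymethoxy)-3-(3-methylbut-2-en-1-yl)phenyl]prop-2-en-1-ol (racemic carbinol) | C=CC(O)c1ccc(OCOC)c(CC=C(C)C)c1OCOC | intermediate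
13 | {2-[(2E)-3-[2,4-bis(methoxymethoxy)-3-(3-methylbut-2-en-1-yl)phenyl]prop-2-en-1-yl]-3,5-dimethoxy-4-(3-methylbut-2-en-1-yl)phenoxy}tri(propan-2-yl)silane | COc1cc(O[Si](C(C)C)(C(C)C)C(C)C)c(C/C=C/c2ccc(OCOC)c(CC=C(C)C)c2OCOC)c(OC)c1CC=C(C)C | intermediate
14 | {2-[(2R)-2-[2,4-bis(methoxymethoxy)-3-(3-methylbut-2-en-1-yl)phenyl]-3,3-dimethoxypropyl]-3,5-dimethoxy-4-(3-methylbut-2-en-1-yl)phenoxy}tri(propan-2-yl)silane | COc1cc(O[Si](C(C)C)(C(C)C)C(C)C)c(C[C@H](c2ccc(OCOC)c(CC=C(C)C)c2OCOC)C(OC)OC)c(OC)c1CC=C(C)C | intermediate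
15 | 2-[(2R)-2-[2,4-bis(methoxymethoxy)-3-(3-methylbut-2-en-1-yl)phenyl]-3,3-dimethoxypropyl]-3,5-dimethoxy-4-(3-methylbut-2-en-1-yl)phenol | COc1cc(O)c(C[C@H](c2ccc(OCOC)c(CC=C(C)C)c2OCOC)C(OC)OC)c(OC)c1CC=C(C)C | intermediate
16 | (3R)-3-[2,4-bis(methoxymethoxy)-3-(3-methylbut-2-en-1-yl)phenyl]-2,5,7-trimethoxy-6-(3-methylbut-2-en-1-yl)-3,4-dihydro-2H-chromene (both C2 epimers) | COc1cc2c(c(OC)c1CC=C(C)C)C[C@H](c1ccc(OCOC)c(CC=C(C)C)c1OCOC)C(OC)O2 | intermediate
17 | (3R)-3-[2,4-bis(methoxymethoxy)-3-(3-methylbut-2-en-1-yl)phenyl]-5,7-dimethoxy-6-(3-methylbut-2-en-1-yl)-3,4-dihydro-2H-chromene | COc1cc2c(c(OC)c1CC=C(C)C)C[C@H](c1ccc(OCOC)c(CC=C(C)C)c1OCOC)CO2 | intermediate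
18 | 4-[(3R)-5,7-dimethoxy-6-(3-methylbut-2-en-1-yl)-3,4-dihydro-2H-chromen-3-yl]-2-(3-methylbut-2-en-1-yl)benzene-1,3-diol (7-O-methyllicoricidin) | COc1cc2c(c(OC)c1CC=C(C)C)C[C@H](c1ccc(O)c(CC=C(C)C)c1O)CO2 | intermediate
19 | 5-[(3R)-5,7-dimethoxy-6-(3-methylbut-2-en-1-yl)-3,4-dihydro-2H-chromen-3-yl]-2-hydroxy-3-(3-methylbut-2-en-1-yl)cyclohexa-2,5-diene-1,4-dione (CNP0241224.1) | COc1cc2c(c(OC)c1CC=C(C)C)C[C@H](C1=CC(=O)C(O)=C(CC=C(C)C)C1=O)CO2 | target

## Step count and risks

Total step count: 11.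
Longest linear sequence: 9 steps (steps 3, 4, 5, 6, 7, 8, 9, 10, 11, from resorcinol); steps 1 and 2 form the second branch, which joins at step 6.

**Step 7 (oxidative aryl shift).** The iodane may attack a prenyl alkene, iodinate a free arene position or abstract hydride from the doubly activated CH2 instead of adding to the styrene, and the ee on this substrate class is untested. The fallback carries both prenyl groups as allyl groups, which are several orders of magnitude less π-nucleophilic than the styrene, and turns them into prenyl groups by cross-metathesis once the styrene is gone. It sets out from 2 and 7 and comes back at 14. Aryllithium 4, made from 2 as in step 2, is quenched with allyl bromide to give [3,5-dimethoxy-4-(prop-2-en-1-yl)phenoxy]tri(propan-2-yl)silane F1. Aryllithium 8, made from 7 as in step 4, and allyl bromide give 1,3-bis(methoxymethoxy)-2-(prop-2-en-1-yl)benzene F2. This is lithiated (n-BuLi, TMEDA) to [2,4-bis(methoxymethoxy)-3-(prop-2-en-1-yl)phenyl]lithium F3 and added to acrolein to give rac-1-[2,4-bis(methoxymethoxy)-3-(prop-2-en-1-yl)phenyl]prop-2-en-1-ol F4. The calcium-catalysed Friedel–Crafts union of F1 and F4 gives the diallyl (E)-1,3-diarylpropene silyl ether F5, and the iodane rearrangement under the step 7 conditions gives the diallyl (R)-acetal silyl ether F6. Double cross-metathesis of F6 with excess 2-methyl-2-butene (Grubbs second-generation catalyst, CH2Cl2, 40 °C) converts both allyl groups into prenyl groups and gives 14.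

**Step 9 (reductive ring closure).** The C2 oxocarbenium ion can lose the benzylic C3 proton to give the 4H-chromene enol ether, which would erode the ee, and BF3 may open a MOM ether early. The fallback closes O1–C2 by SN2 at a primary carbon, so no cation is formed next to C3. It sets out from 15 and comes back at 17. Mild aqueous acid (PPTS, acetone/H2O, rt) hydrolyses the dimethyl acetal to the lactol (3R)-3-[2,4-bis(methoxymethoxy)-3-(3-methylbut-2-en-1-yl)phenyl]-5,7-dimethoxy-6-(3-methylbut-2-en-1-yl)-3,4-dihydro-2H-chromen-2-ol F7. NaBH4 (MeOH, 0 °C) reduces this through its open hydroxy-aldehyde form to 2-[(2R)-2-[2,4-bis(methoxymethoxy)-3-(3-methylbut-2-en-1-yl)phenyl]-3-hydroxypropyl]-3,5-dimethoxy-4-(3-methylbut-2-en-1-yl)phenol F8. Mitsunobu etherification (PPh3, DIAD, THF, 0 °C) of the phenol with the primary alcohol gives 17.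

**Step 11 (quinone formation).** The radical oxidation may stop short, over-oxidise or give a product that is hard to purify. The fallback brings in the third oxygen by a two-electron sequence before the final oxidation. It sets out from 18 and comes back at 19. Ortho-formylation (MgCl2, Et3N, paraformaldehyde, MeCN, reflux) at C5′, the only free position ortho to a phenolic OH, gives 5-[(3R)-5,7-dimethoxy-6-(3-methylbut-2-en-1-yl)-3,4-dihydro-2H-chromen-3-yl]-2,4-dihydroxy-3-(3-methylbut-2-en-1-yl)benzaldehyde F9. Dakin oxidation (H2O2, aq. NaOH, THF, 0 °C) gives 5-[(3R)-5,7-dimethoxy-6-(3-methylbut-2-en-1-yl)-3,4-dihydro-2H-chromen-3-yl]-3-(3-methylbut-2-en-1-yl)benzene-1,2,4-triol F10. This hydroxyhydroquinone is oxidised by air (or Ag2O, Et2O) to 19.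

## Further compounds

F1 | step 7 | [3,5-dimethoxy-4-(prop-2-en-1-yl)phenoxy]tri(propan-2-yl)silane | C=CCc1c(OC)cc(O[Si](C(C)C)(C(C)C)C(C)C)cc1OC
F2 | step 7 | 1,3-bis(methoxymethoxy)-2-(prop-2-en-1-yl)benzene | C=CCc1c(OCOC)cccc1OCOC
F3 | step 7 | [2,4-bis(methoxymethoxy)-3-(prop-2-en-1-yl)phenyl]lithium | [Li]c1ccc(OCOC)c(CC=C)c1OCOC
F4 | step 7 | rac-1-[2,4-bis(methoxymethoxy)-3-(prop-2-en-1-yl)phenyl]prop-2-en-1-ol | C=CCc1c(OCOC)ccc(C(O)C=C)c1OCOC
F5 | step 7 | {2-[(2E)-3-[2,4-bis(methoxymethoxy)-3-(prop-2-en-1-yl)phenyl]prop-2-en-1-yl]-3,5-dimethoxy-4-(prop-2-en-1-yl)phenoxy}tri(propan-2-yl)silane | COc1cc(O[Si](C(C)C)(C(C)C)C(C)C)c(C/C=C/c2ccc(OCOC)c(CC=C)c2OCOC)c(OC)c1CC=C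
F6 | step 7 | {2-[(2R)-2-[2,4-bis(methoxymethoxy)-3-(prop-2-en-1-yl)phenyl]-3,3-dimethoxypropyl]-3,5-dimethoxy-4-(prop-2-en-1-yl)phenoxy}tri(propan-2-yl)silane | COc1cc(O[Si](C(C)C)(C(C)C)C(C)C)c(C[C@H](c2ccc(OCOC)c(CC=C)c2OCOC)C(OC)OC)c(OC)c1CC=C
F7 | step 9 | (3R)-3-[2,4-bis(methoxymethoxy)-3-(3-methylbut-2-en-1-yl)phenyl]-5,7-dimethoxy-6-(3-methylbut-2-en-1-yl)-3,4-dihydro-2H-chromen-2-ol | COc1cc2c(c(OC)c1CC=C(C)C)C[C@H](c1ccc(OCOC)c(CC=C(C)C)c1OCOC)C(O)O2
F8 | step 9 | 2-[(2R)-2-[2,4-bis(methoxymethoxy)-3-(3-methylbut-2-en-1-yl)phenyl]-3-hydroxypropyl]-3,5-dimethoxy-4-(3-methylbut-2-en-1-yl)phenol | COc1cc(O)c(C[C@H](c2ccc(OCOC)c(CC=C(C)C)c2OCOC)CO)c(OC)c1CC=C(C)C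
F9 | step 11 | 5-[(3R)-5,7-dimethoxy-6-(3-methylbut-2-en-1-yl)-3,4-dihydro-2H-chromen-3-yl]-2,4-dihydroxy-3-(3-methylbut-2-en-1-yl)benzaldehyde | COc1cc2c(c(OC)c1CC=C(C)C)C[C@H](c1cc(C=O)c(O)c(CC=C(C)C)c1O)CO2
F10 | step 11 | 5-[(3R)-5,7-dimethoxy-6-(3-methylbut-2-en-1-yl)-3,4-dihydro-2H-chromen-3-yl]-3-(3-methylbut-2-en-1-yl)benzene-1,2,4-triol | COc1cc2c(c(OC)c1CC=C(C)C)C[C@H](c1cc(O)c(O)c(CC=C(C)C)c1O)CO2
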